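- Time is what I count here. By 4.2 min the spring run stands at 0.273 M of J, and the winter run has the same charge of Q (substrate) and G (catalyst) but starts with 1.00 M of J.

| setting | spring | noon | dawn | midnight | winter |
|---|---|---|---|---|---|
| Q | 1.00 M | 0.400 M | 1.50 M | 1.00 M | 1.00 M |
| G | 0.00200 M | 0.00200 M | 0.00200 M | 0.00400 M | 0.00200 M |
| J |  |  |  |  | 1.00 M |
| time |  |  |  |  | 4.2 min |

- spring run (time / min: [J] / M): 0.70: 0.082; 1.4: 0.161; 2.1: 0.202; 2.8: 0.230; 3.5: 0.259; 4.2: 0.273
- noon run (time / min: [J] / M): 0.70: 0.025; 1.4: 0.047; 2.1: 0.060; 2.8: 0.082; 3.5: 0.088; 4.2: 0.084
- dawn run (time / min: [J] / M): 0.70: 0.115; 1.4: 0.210; 2.1: 0.269; 2.8: 0.323; 3.5: 0.371; 4.2: 0.381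
- midnight run (time / min: [J] / M): 0.70: 0.169; 1.4: 0.283; 2.1: 0.367; 2.8: 0.396; 3.5: 0.403; 4.2: 0.421

(scatter of a reading: 0.005 M)

- Overall: Q -> J, with G as catalyst.
- Constant volume, constant temperature.
- Readings of a species count what is bound in complexes too.
- An order is taken over about fifteen percent of the charge, up and down.
- A share of J counts the J that was charged too.

- order of the initial rate in [Q], near the charge of the spring run, the rate being that where two percent of its Q are J (one fixed amount of J, the same in the runs compared)
- order of the initial rate in [G], near the charge of the spring run, the rate being that where two percent of its Q are J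
- J in the winter run at 4.2 min, as a share of the Q charged

- Over its first 1.4 min the readings of the spring run give J made at 0.115 M min⁻¹ on average. That gives τ = 2.37 min, the stall time, an apparent lifetime: the time the early rate needs to make the last spring reading. The asked time is therefore 1.77 stall times.
- I start with the main step on its own: the charged J stays and the early rate runs on, which puts the winter run at 148 % of the Q charged.
- Next I let the catalyst stall: I stop the fresh J of the winter run at the spring reading, and my estimate for the winter run comes down to 127 %.
- Then I suppose instead that the stall is J disappearing with lifetime τ. On that supposition the charged J keeps 17.0 %, and with the fresh J added my estimate for the winter run is 44.3 %.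
- My own reckoning is a range between these last two numbers, since I cannot tell from τ how the stall divides between catalyst and J.
- The forecast gives orders of 1.1 in Q and 1.2 in G, and 122 % for the winter run, on this ground: “That points to catalyst death independent of Q and J, not product inhibition.”
- The flask gives orders of 0.86 and 1.0, and 86.1 % for the winter run.

    G + Q ⇌ GQ, settled at all times (0.1420 M⁻¹)
    GQ + Q ⇌ GQ2, settled at all times (11.30 M⁻¹)
    GQ2 → J + GQ (126.6 min⁻¹)
    J → Qe (0.1236 min⁻¹)
    G + Q → Qa + Q (0.4830 M⁻¹ min⁻¹)

- The winter run ends below the forecast through the step from J to Qe: with that step taken away the winter run reaches 136 %, against 86.1 % with it. The lifetime of J is 8.09 min, so the asked time is 0.519 lifetimes and the charged J keeps 59.5 %, which leaves 27 percentage points of fresh J in the winter run. Counted the same way, with the early rate of the spring run, the fresh J of the winter run without the step gives a stall time of 3.12 min, longer than the 2.37 min of the spring run.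

(All runs are calculated for an exercise; scatter was added.)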